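**Plan**
- Retrosynthesis: pyran ring B is cut twice, at C4–C4a and at O2–C3, leaving a ring-A enol triflate with a CH2OH on C-8a and free (E)-pent-2-en-4-ynoic acid. The C-6 ester is then cut at its alkyl C–O bond (epoxide + arenecarboxylic acid).
- Forward: ring A comes from (R)-carvone by epoxidation, α'-hydroxymethylation, epoxide opening by the arenecarboxylate, excision of the isopropenyl group to a 1,3-dione and enol triflation. Ring B and the whole side chain are then joined in one Sonogashira/oxa-Michael domino, and removal of two MOM groups ends the route.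
- Enabling feature: the C-8 ketone of ring A is conjugated through C8a=C4a with the new alkyne, so the distal alkyne carbon is its δ-acceptor position. The C-8a CH2OH oxygen lies in reach of that carbon for a six-membered (6-endo) closure.
- Stereochemistry: C-5 of carvone directs the epoxide trans; SN2 opening inverts the secondary carbon and gives the (6S,7R) trans-hydroxy ester. The carvone stereocentre is then erased as C-4a, and the E-alkene comes from a Horner–Wadsworth–Emmons reaction.

Key step: step 13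

Assumption: dione 18 is drawn as its diketo tautomer (it should be enolised, so its C-4 configuration is left open), and acids formed under amine conditions are drawn as free acids.

**Step 1**
Reactants: 1 2,3,4-trimethoxy-6-methylbenzaldehyde
Product: 2 2,3,4-trihydroxy-6-methylbenzaldehyde
Conditions: BBr3 (4 equiv), CH2Cl2, −78 °C to rt; then H2O
Reagents that add atoms: none
Why: Exhaustive Lewis-acid demethylation of aryl methyl ethers (bromide attacks the O-methyl of the boron-complexed ether) should free the symmetric pyrogallol pattern, whose 2-OH is then set apart by its hydrogen bond to the formyl group.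

**Step 2**
Reactants: 2 2,3,4-trihydroxy-6-methylbenzaldehyde
Product: 3 2-hydroxy-3,4-bis(methoxymethoxy)-6-methylbenzaldehyde
Conditions: MOMCl (2.2 equiv), K2CO3 (2.5 equiv), acetone, 0 °C to rt
Reagents that add atoms: chloromethyl methyl ether COCCl
Why: Williamson-type O-alkylation under weak base should cap the 4- and 3-OH and leave the 2-OH, which is chelated to the aldehyde and least nucleophilic, as is usual for 2,3,4-trihydroxyaryl carbonyl compounds.

**Step 3**
Reactants: 3 2-hydroxy-3,4-bis(methoxymethoxy)-6-methylbenzaldehyde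
Product: 4 2-methoxy-3,4-bis(methoxymethoxy)-6-methylbenzaldehyde
Conditions: MeI (1.5 equiv), K2CO3, DMF, 40 °C
Reagents that add atoms: iodomethane CI
Why: Williamson methylation of the remaining chelated phenol in a dipolar aprotic solvent fixes the 2-OMe group of the target.

**Step 4**
Reactants: 4 2-methoxy-3,4-bis(methoxymethoxy)-6-methylbenzaldehyde
Product: 5 2-methoxy-3,4-bis(methoxymethoxy)-6-methylbenzoic acid
Conditions: NaClO2, NaH2PO4, 2-methylbut-2-ene, t-BuOH/H2O, rt
Reagents that add atoms: sodium chlorite [Na+].[O-]Cl=O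
Why: Pinnick oxidation converts the hindered aldehyde into the acid at a pH the MOM acetals tolerate, while the alkene scavenger keeps hypochlorous acid away from the electron-rich ring.

**Step 5**
Reactants: 6 3-(trimethylsilyl)prop-2-ynal; 7 triethyl phosphonoacetate
Product: 8 ethyl (2E)-5-(trimethylsilyl)pent-2-en-4-ynoate
Conditions: NaH, THF, 0 °C to rt
Reagents that add atoms: none
Why: Horner–Wadsworth–Emmons olefination with a stabilised phosphonate anion should give the E-enoate through the thermodynamically preferred anti oxaphosphetane.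

**Step 6**
Reactants: 8 ethyl (2E)-5-(trimethylsilyl)pent-2-en-4-ynoate
Product: 9 (2E)-pent-2-en-4-ynoic acid
Conditions: LiOH·H2O (3 equiv), THF/H2O, 0 °C to rt; then 1 M HCl
Reagents that add atoms: lithium hydroxide [Li+].[OH-]
Why: Hydroxide saponifies the ester and cleaves the C(sp)–Si bond in the same operation, and the E-alkene keeps the carboxylate away from the alkyne so that no lactone can form.

**Step 7**
Reactants: 10 (R)-carvone
Product: 11 (1R,4R,6R)-1-methyl-4-(prop-1-en-2-yl)-7-oxabicyclo[4.1.0]heptan-2-one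
Conditions: 30% H2O2, NaOH (0.3 equiv), MeOH, 0 °C
Reagents that add atoms: hydrogen peroxide OO
Why: Weitz–Scheffer nucleophilic epoxidation should touch only the enone alkene, and hydroperoxide adds anti to the C-5 isopropenyl group, so the epoxide is trans to it; this sets the future C-7 and the face for C-6.

**Step 8**
Reactants: 11 (1R,4R,6R)-1-methyl-4-(prop-1-en-2-yl)-7-oxabicyclo[4.1.0]heptan-2-one
Product: 14 (1R,3R,4R,6R)-3-({[tert-butyl(dimethyl)silyl]oxy}methyl)-1-methyl-4-(prop-1-en-2-yl)-7-oxabicyclo[4.1.0]heptan-2-one, via lithium enolate 12 (not isolated), via lithium aldolate 13 (not isolated)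
Conditions: LiN(i-Pr)2 (1.1 equiv), THF, −78 °C; monomeric CH2O in THF, −78 °C; then TBSOTf (1.2 equiv), −78 to 0 °C
Reagents that add atoms: formaldehyde C=O; tert-butyldimethylsilyl trifluoromethanesulfonate CC(C)(C)[Si](C)(C)OS(=O)(=O)C(F)(F)F
Why: Only C-3 can be enolised, the aldol addition to formaldehyde should occur anti to the isopropenyl group, and silylation of the lithium alkoxide in the flask blocks retro-aldol loss; the new stereocentre is erased later.

**Step 9**
Reactants: 14 (1R,3R,4R,6R)-3-({[tert-butyl(dimethyl)silyl]oxy}methyl)-1-methyl-4-(prop-1-en-2-yl)-7-oxabicyclo[4.1.0]heptan-2-one; 5 2-methoxy-3,4-bis(methoxymethoxy)-6-methylbenzoic acid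
Product: 15 (1S,2R,4R,5R)-4-({[tert-butyl(dimethyl)silyl]oxy}methyl)-2-hydroxy-2-methyl-3-oxo-5-(prop-1-en-2-yl)cyclohexyl 2-methoxy-3,4-bis(methoxymethoxy)-6-methylbenzoate
Conditions: 5 (1.5 equiv), Cs2CO3 (0.3 equiv), DMF, 70 °C
Reagents that add atoms: none
Why: SN2 opening of the α,β-epoxy ketone by the cesium carboxylate should occur at the β-carbon, because the α-carbon is quaternary and next to the carbonyl. Inversion there gives the S ester centre trans to the retained R tertiary alcohol, and the hindered acid reacts through its unhindered oxygen.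

**Step 10**
Reactants: 15 (1S,2R,4R,5R)-4-({[tert-butyl(dimethyl)silyl]oxy}methyl)-2-hydroxy-2-methyl-3-oxo-5-(prop-1-en-2-yl)cyclohexyl 2-methoxy-3,4-bis(methoxymethoxy)-6-methylbenzoate
Product: 18 (1S,2R)-4-({[tert-butyl(dimethyl)silyl]oxy}methyl)-2-hydroxy-2-methyl-3,5-dioxocyclohexyl 2-methoxy-3,4-bis(methoxymethoxy)-6-methylbenzoate, via methoxy hydroperoxide 16 (not isolated), via TEMPO alkoxyamine 17 (not isolated)
Conditions: O3 (titrated), MeOH/CH2Cl2, −78 °C; then FeSO4·7H2O (1.2 equiv), TEMPO (1.5 equiv), −78 °C to rt; then mCPBA (2.2 equiv), rt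
Reagents that add atoms: TEMPO CC1(C)CCCC(C)(C)N1[O]
Why: Oxodealkenylation: ozonolysis in methanol gives the methoxy hydroperoxide, divalent iron cleaves its O–O bond, β-scission of the alkoxy radical expels the ring radical, TEMPO traps it, and peracid N-oxidation with elimination leaves the ketone. The reaction type is known for isopropenyl groups of carvone-type ketones and here erases the relay stereocentre.

**Step 11**
Reactants: 18 (1S,2R)-4-({[tert-butyl(dimethyl)silyl]oxy}methyl)-2-hydroxy-2-methyl-3,5-dioxocyclohexyl 2-methoxy-3,4-bis(methoxymethoxy)-6-methylbenzoate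
Product: 19 (1S,2R)-4-({[tert-butyl(dimethyl)silyl]oxy}methyl)-2-hydroxy-2-methyl-3-oxo-5-{[(trifluoromethyl)sulfonyl]oxy}cyclohex-4-en-1-yl 2-methoxy-3,4-bis(methoxymethoxy)-6-methylbenzoate
Conditions: PhNTf2 (1.1 equiv), Et3N (1.5 equiv), CH2Cl2, 0 °C to rt
Reagents that add atoms: N-phenylbis(trifluoromethanesulfonimide) O=S(=O)(N(c1ccccc1)S(=O)(=O)C(F)(F)F)C(F)(F)F
Why: O-sulfonylation of the 1,3-dione enolate should occur at the oxygen remote from the quaternary C(OH)Me centre (less hindered; the other carbonyl is hydrogen-bonded to the α-hydroxyl), and the mild triflimide leaves the tertiary alcohol alone.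

**Step 12**
Reactants: 19 (1S,2R)-4-({[tert-butyl(dimethyl)silyl]oxy}methyl)-2-hydroxy-2-methyl-3-oxo-5-{[(trifluoromethyl)sulfonyl]oxy}cyclohex-4-en-1-yl 2-methoxy-3,4-bis(methoxymethoxy)-6-methylbenzoate
Product: 20 (1S,2R)-2-hydroxy-4-(hydroxymethyl)-2-methyl-3-oxo-5-{[(trifluoromethyl)sulfonyl]oxy}cyclohex-4-en-1-yl 2-methoxy-3,4-bis(methoxymethoxy)-6-methylbenzoate
Conditions: HF·pyridine, THF/pyridine, 0 °C to rt
Reagents that add atoms: none
Why: Fluoride-mediated cleavage of the primary alkyl silyl ether under weakly acidic conditions should leave the vinyl triflate, the MOM acetals and the hindered benzoate untouched.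

**Step 13**
Reactants: 20 (1S,2R)-2-hydroxy-4-(hydroxymethyl)-2-methyl-3-oxo-5-{[(trifluoromethyl)sulfonyl]oxy}cyclohex-4-en-1-yl 2-methoxy-3,4-bis(methoxymethoxy)-6-methylbenzoate; 9 (2E)-pent-2-en-4-ynoic acid
Product: 22 (2E)-3-[(6S,7R)-7-hydroxy-6-{[2-methoxy-3,4-bis(methoxymethoxy)-6-methylbenzoyl]oxy}-7-methyl-8-oxo-5,6,7,8-tetrahydro-1H-isochromen-3-yl]prop-2-enoic acid, via enynone acid 21 (not isolated)
Conditions: PdCl2(PPh3)2 (5 mol %), CuI (10 mol %), i-Pr2NEt (4 equiv), degassed MeCN, 0 °C to rt; then DABCO (0.3 equiv), 40 °C, same flask; citric acid work-up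
Reagents that add atoms: none
Why: Zerovalent palladium inserts into the C–OTf bond of 20, the copper acetylide of 9 transmetalates and reductive elimination forms the C4–C4a bond to give enynone 21; the primary hydroxyl on the C-8a methylene then adds under amine catalysis to the distal alkyne carbon, which is the δ-position of the C-8 ketone (C8=O, C8a=C4a, C≡C), and protonation of the allenyl enolate completes the O2–C3 bond. The closest known reaction types are the tandem Sonogashira coupling–cycloisomerisation of ortho-halobenzyl alcohols to 1H-isochromenes and the amine-catalysed oxa-Michael addition of alcohols to ynones. Ring B (the pyran) closes in the 6-endo-dig mode and no bond of ring A is touched. No stereocentre is created: C-6 and C-7 are spectators and the E-alkene of 9 is carried through unchanged. The step needs 6-endo instead of 5-exo closure (which would end in a furan) and no β-elimination of the C-6 benzoate; the first should be secured by the ring ketone, which polarises the alkyne toward attack at the distal carbon, and by carrying the side chain as its carboxylate, which is no competing Michael acceptor, and the second by using only weak tertiary amines near room temperature.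

**Step 14**
Reactants: 22 (2E)-3-[(6S,7R)-7-hydroxy-6-{[2-methoxy-3,4-bis(methoxymethoxy)-6-methylbenzoyl]oxy}-7-methyl-8-oxo-5,6,7,8-tetrahydro-1H-isochromen-3-yl]prop-2-enoic acid
Product: 23 (2E)-3-[(6S,7R)-6-[(3,4-dihydroxy-2-methoxy-6-methylbenzoyl)oxy]-7-hydroxy-7-methyl-8-oxo-5,6,7,8-tetrahydro-1H-isochromen-3-yl]prop-2-enoic acid
Conditions: TFA/CH2Cl2 (1:4), H2O (5 equiv), 0 °C to rt
Reagents that add atoms: none
Why: Acid-catalysed hydrolysis of the two aryl MOM acetals should free the catechol, while the dienyl ether (a doubly vinylogous ester), the di-ortho-substituted benzoate and the tertiary α-ketol are expected to survive.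

**Compound list**
1 | 2,3,4-trimethoxy-6-methylbenzaldehyde | COc1cc(C)c(C=O)c(OC)c1OC | starting material
2 | 2,3,4-trihydroxy-6-methylbenzaldehyde | Cc1cc(O)c(O)c(O)c1C=O | intermediate
3 | 2-hydroxy-3,4-bis(methoxymethoxy)-6-methylbenzaldehyde | Cc1cc(OCOC)c(OCOC)c(O)c1C=O | intermediate
4 | 2-methoxy-3,4-bis(methoxymethoxy)-6-methylbenzaldehyde | COc1c(OCOC)c(OCOC)cc(C)c1C=O | intermediate
5 | 2-methoxy-3,4-bis(methoxymethoxy)-6-methylbenzoic acid | COc1c(OCOC)c(OCOC)cc(C)c1C(=O)O | intermediate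
6 | 3-(trimethylsilyl)prop-2-ynal | C[Si](C)(C)C#CC=O | starting material
7 | triethyl phosphonoacetate | CCOC(=O)CP(=O)(OCC)OCC | starting material
8 | ethyl (2E)-5-(trimethylsilyl)pent-2-en-4-ynoate | CCOC(=O)/C=C/C#C[Si](C)(C)C | intermediate
9 | (2E)-pent-2-en-4-ynoic acid | C#C/C=C/C(=O)O | intermediate
10 | (R)-carvone, (5R)-2-methyl-5-(prop-1-en-2-yl)cyclohex-2-en-1-one | CC1=CC[C@H](CC1=O)C(C)=C | starting material
11 | (1R,4R,6R)-1-methyl-4-(prop-1-en-2-yl)-7-oxabicyclo[4.1.0]heptan-2-one (epoxide trans to isopropenyl) | C=C(C)[C@H]1CC(=O)[C@]2(C)O[C@@H]2C1 | intermediate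
12 | lithium enolate of 11 (C2–C3 enolate) | C=C(C)[C@H]1C=C([O-])[C@]2(C)O[C@@H]2C1.[Li+] | intermediate
13 | lithium alkoxide of the 3-hydroxymethyl ketone (CH2O− trans to isopropenyl) | C=C(C)[C@H]1[C@H](C[O-])C(=O)[C@]2(C)O[C@@H]2C1.[Li+] | intermediate
14 | (1R,3R,4R,6R)-3-({[tert-butyl(dimethyl)silyl]oxy}methyl)-1-methyl-4-(prop-1-en-2-yl)-7-oxabicyclo[4.1.0]heptan-2-one | C=C(C)[C@H]1[C@H](CO[Si](C)(C)C(C)(C)C)C(=O)[C@]2(C)O[C@@H]2C1 | intermediate
15 | (1S,2R,4R,5R)-4-({[tert-butyl(dimethyl)silyl]oxy}methyl)-2-hydroxy-2-methyl-3-oxo-5-(prop-1-en-2-yl)cyclohexyl 2-methoxy-3,4-bis(methoxymethoxy)-6-methylbenzoate | COc1c(OCOC)c(OCOC)cc(C)c1C(=O)O[C@H]1C[C@@H](C(C)=C)[C@H](CO[Si](C)(C)C(C)(C)C)C(=O)[C@]1(C)O | intermediate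
16 | (1S,2R,4R,5R)-4-({[tert-butyl(dimethyl)silyl]oxy}methyl)-5-(1-hydroperoxy-1-methoxyethyl)-2-hydroxy-2-methyl-3-oxocyclohexyl 2-methoxy-3,4-bis(methoxymethoxy)-6-methylbenzoate (side-chain carbon as a mixture) | COc1c(OCOC)c(OCOC)cc(C)c1C(=O)O[C@H]1C[C@@H](C(C)(OC)OO)[C@H](CO[Si](C)(C)C(C)(C)C)C(=O)[C@]1(C)O | intermediate
17 | (1S,2R)-4-({[tert-butyl(dimethyl)silyl]oxy}methyl)-2-hydroxy-2-methyl-3-oxo-5-[(2,2,6,6-tetramethylpiperidin-1-yl)oxy]cyclohexyl 2-methoxy-3,4-bis(methoxymethoxy)-6-methylbenzoate (C-5 as a mixture, C-4 as in 15) | COc1c(OCOC)c(OCOC)cc(C)c1C(=O)O[C@H]1CC(ON2C(C)(C)CCCC2(C)C)[C@H](CO[Si](C)(C)C(C)(C)C)C(=O)[C@]1(C)O | intermediate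
18 | (1S,2R)-4-({[tert-butyl(dimethyl)silyl]oxy}methyl)-2-hydroxy-2-methyl-3,5-dioxocyclohexyl 2-methoxy-3,4-bis(methoxymethoxy)-6-methylbenzoate (enolised, C-4 open) | COc1c(OCOC)c(OCOC)cc(C)c1C(=O)O[C@H]1CC(=O)C(CO[Si](C)(C)C(C)(C)C)C(=O)[C@]1(C)O | intermediate
19 | (1S,2R)-4-({[tert-butyl(dimethyl)silyl]oxy}methyl)-2-hydroxy-2-methyl-3-oxo-5-{[(trifluoromethyl)sulfonyl]oxy}cyclohex-4-en-1-yl 2-methoxy-3,4-bis(methoxymethoxy)-6-methylbenzoate | COc1c(OCOC)c(OCOC)cc(C)c1C(=O)O[C@H]1CC(OS(=O)(=O)C(F)(F)F)=C(CO[Si](C)(C)C(C)(C)C)C(=O)[C@]1(C)O | intermediate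
20 | (1S,2R)-2-hydroxy-4-(hydroxymethyl)-2-methyl-3-oxo-5-{[(trifluoromethyl)sulfonyl]oxy}cyclohex-4-en-1-yl 2-methoxy-3,4-bis(methoxymethoxy)-6-methylbenzoate | COc1c(OCOC)c(OCOC)cc(C)c1C(=O)O[C@H]1CC(OS(=O)(=O)C(F)(F)F)=C(CO)C(=O)[C@]1(C)O | intermediate
21 | (2E)-5-[(4R,5S)-4-hydroxy-2-(hydroxymethyl)-5-{[2-methoxy-3,4-bis(methoxymethoxy)-6-methylbenzoyl]oxy}-4-methyl-3-oxocyclohex-1-en-1-yl]pent-2-en-4-ynoic acid | COc1c(OCOC)c(OCOC)cc(C)c1C(=O)O[C@H]1CC(C#C/C=C/C(=O)O)=C(CO)C(=O)[C@]1(C)O | intermediate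
22 | (2E)-3-[(6S,7R)-7-hydroxy-6-{[2-methoxy-3,4-bis(methoxymethoxy)-6-methylbenzoyl]oxy}-7-methyl-8-oxo-5,6,7,8-tetrahydro-1H-isochromen-3-yl]prop-2-enoic acid | COc1c(OCOC)c(OCOC)cc(C)c1C(=O)O[C@H]1CC2=C(COC(/C=C/C(=O)O)=C2)C(=O)[C@]1(C)O | intermediate
23 | (2E)-3-[(6S,7R)-6-[(3,4-dihydroxy-2-methoxy-6-methylbenzoyl)oxy]-7-hydroxy-7-methyl-8-oxo-5,6,7,8-tetrahydro-1H-isochromen-3-yl]prop-2-enoic acid | COc1c(O)c(O)cc(C)c1C(=O)O[C@H]1CC2=C(COC(/C=C/C(=O)O)=C2)C(=O)[C@]1(C)O | target

**Totals**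
Total step count: 14. Longest linear sequence: 10 steps (steps 1–4, then 9–14).

**Steps most likely to fail**

Step 13. The ring may close in the 5-exo mode and then aromatise to a furan, or the base may cause elimination of the C-6 benzoate through the γ-methylene. The fallback sets out from 20 and returns at 23. Sonogashira coupling of 20 with 3,3-diethoxyprop-1-yne (PdCl2(PPh3)2, CuI, Et3N) should give the isolated enynone acetal F1, whose alkyne carries no second acceptor. A separately tuned 6-endo oxa-Michael closure (DABCO or catalytic Cs2CO3) should then give the pyran acetal F2. PPTS in wet acetone should unmask the pyran aldehyde F3, and a Wittig reaction with tert-butyl (triphenylphosphoranylidene)acetate should give the tert-butyl ester F4. The acid treatment of step 14 then cleaves the tert-butyl ester together with the MOM ethers to reach 23.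

Step 9. The bulky arenecarboxylate may attack the neopentyl-type epoxide carbon too slowly, so that thermal breakdown of the epoxy ketone competes. The fallback sets out from 14 and returns at 15, and makes the ester by acylation instead of by carboxylate alkylation. Opening with the small nucleophile cesium acetate (CsOAc, DMF, 70 °C) should give the trans-hydroxy acetate F5, and methanolysis (K2CO3, MeOH, 0 °C) the trans-diol F6. Acid 5 is converted with 1-chloro-N,N,2-trimethylprop-1-en-1-amine into the acid chloride F7. Acylation of the secondary hydroxyl of F6 with F7 (pyridine, DMAP) should give 15.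

Step 10. Ozone may attack the electron-rich arene, the ring radical may be trapped incompletely, or the peracid may over-oxidise the enolised dione. The fallback sets out from 15 and returns at 18, and replaces the radical excision by a cationic 1,2-shift. Ozonolysis in MeOH/CH2Cl2 followed by Ac2O, Et3N and DMAP (Criegee rearrangement, retention at the migrating carbon) should give the ring acetate F8. Base-free enzymatic hydrolysis (Candida antarctica lipase B, pH 7 buffer/MTBE), chosen to avoid β-elimination of the acetate, should give the β-hydroxy ketone F9. Dess–Martin periodinane should then give 18.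

**Further compounds**
F1 | step 13 | (1S,2R)-5-(3,3-diethoxyprop-1-yn-1-yl)-2-hydroxy-4-(hydroxymethyl)-2-methyl-3-oxocyclohex-4-en-1-yl 2-methoxy-3,4-bis(methoxymethoxy)-6-methylbenzoate | COc1c(OCOC)c(OCOC)cc(C)c1C(=O)O[C@H]1CC(C#CC(OCC)OCC)=C(CO)C(=O)[C@]1(C)O
F2 | step 13 | (6S,7R)-3-(diethoxymethyl)-7-hydroxy-7-methyl-8-oxo-5,6,7,8-tetrahydro-1H-isochromen-6-yl 2-methoxy-3,4-bis(methoxymethoxy)-6-methylbenzoate | COc1c(OCOC)c(OCOC)cc(C)c1C(=O)O[C@H]1CC2=C(COC(C(OCC)OCC)=C2)C(=O)[C@]1(C)O
F3 | step 13 | (6S,7R)-3-formyl-7-hydroxy-7-methyl-8-oxo-5,6,7,8-tetrahydro-1H-isochromen-6-yl 2-methoxy-3,4-bis(methoxymethoxy)-6-methylbenzoate | COc1c(OCOC)c(OCOC)cc(C)c1C(=O)O[C@H]1CC2=C(COC(C=O)=C2)C(=O)[C@]1(C)O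
F4 | step 13 | tert-butyl (2E)-3-[(6S,7R)-7-hydroxy-6-{[2-methoxy-3,4-bis(methoxymethoxy)-6-methylbenzoyl]oxy}-7-methyl-8-oxo-5,6,7,8-tetrahydro-1H-isochromen-3-yl]prop-2-enoate | COc1c(OCOC)c(OCOC)cc(C)c1C(=O)O[C@H]1CC2=C(COC(/C=C/C(=O)OC(C)(C)C)=C2)C(=O)[C@]1(C)O
F5 | step 9 | (1S,2R,4R,5R)-4-({[tert-butyl(dimethyl)silyl]oxy}methyl)-2-hydroxy-2-methyl-3-oxo-5-(prop-1-en-2-yl)cyclohexyl acetate | CC(=O)O[C@H]1C[C@@H](C(C)=C)[C@H](CO[Si](C)(C)C(C)(C)C)C(=O)[C@]1(C)O
F6 | step 9 | (2R,3S,5R,6R)-6-({[tert-butyl(dimethyl)silyl]oxy}methyl)-2,3-dihydroxy-2-methyl-5-(prop-1-en-2-yl)cyclohexan-1-one | O[C@H]1C[C@@H](C(C)=C)[C@H](CO[Si](C)(C)C(C)(C)C)C(=O)[C@]1(C)O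
F7 | step 9 | 2-methoxy-3,4-bis(methoxymethoxy)-6-methylbenzoyl chloride | COc1c(OCOC)c(OCOC)cc(C)c1C(=O)Cl
F8 | step 10 | (1S,2R,4S,5R)-5-(acetyloxy)-4-({[tert-butyl(dimethyl)silyl]oxy}methyl)-2-hydroxy-2-methyl-3-oxocyclohexyl 2-methoxy-3,4-bis(methoxymethoxy)-6-methylbenzoate | COc1c(OCOC)c(OCOC)cc(C)c1C(=O)O[C@H]1C[C@@H](OC(C)=O)[C@H](CO[Si](C)(C)C(C)(C)C)C(=O)[C@]1(C)O
F9 | step 10 | (1S,2R,4S,5R)-4-({[tert-butyl(dimethyl)silyl]oxy}methyl)-2,5-dihydroxy-2-methyl-3-oxocyclohexyl 2-methoxy-3,4-bis(methoxymethoxy)-6-methylbenzoate | COc1c(OCOC)c(OCOC)cc(C)c1C(=O)O[C@H]1C[C@@H](O)[C@H](CO[Si](C)(C)C(C)(C)C)C(=O)[C@]1(C)O
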